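## Structural features

The target is a 2,6-diaryl-3,7-dioxabicyclo[3.3.0]octane (furofuran lignan). Two tetrahydrofuran rings are cis-fused through the C8–C8' bond; ring A (4-hydroxy-3-methoxyphenyl) sits on C7, ring B (3-hydroxy-4,5-dimethoxyphenyl) on C7', and the ether bridges run C7–O–C9' and C7'–O–C9. The four stereocentres C7, C8, C8' and C7' are contiguous, (7S,8R,8'R,7'S), with both aryl groups on the convex (exo) face. The bicyclic core is C2-symmetric but the two aryl groups differ, so dimerising one C6–C3 unit is excluded and each half must enter by a different kind of reactivity. The fragile points are the benzylic ether carbons C7 and C7', each activated by a para-oxygenated ring: acid ionises them (epimerisation, Friedel–Crafts capture by the other ring) and palladium with hydrogen can cleave them. The two free phenols must be masked through all carbanion, hydride and cation chemistry. Because C7 and C7' ionise so readily they are correctable late; the real difficulty is the absolute configuration of the non-epimerisable bridgeheads C8 and C8' and the unambiguous placement of ring A and ring B. The key step exploits the chain C9'–C8'–C8–C9: with C9' as a lactone carbonyl and C9 as an acetal carbon it is a 5-alkoxybutenolide. Its β-carbon C8 is an acceptor and its α-carbon C8' becomes a donor after conjugate addition. Each bridgehead can therefore take up one benzylic carbon (C7 as an acyl-anion equivalent, C7' as an aldehyde) under control of a removable stereocentre at C9.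

## Logic of the disconnections

19 ⇒ 18. The two phenolic O–H bonds are traced back to O–benzyl bonds. The phenols would not survive the organolithium, the hydride or the cation chemistry, and a benzyl ether tolerates all of them. Nothing is gained in skeleton, only in compatibility. The forward step must cleave two aryl O–CH2Ph bonds without opening the benzylic ring bonds C7–O and C7'–O.

18 ⇒ 16 (through 17). The ring bonds C7–O and C7'–O are cut, the oxygen atoms staying on C9' and C9. Both benzylic carbons carry para-alkoxyaryl groups, so these bonds can be made through cations. Both rings disappear and C7 and C7' no longer need control: 16 may be any mixture at these two centres. The forward step must close each cation on the exo face, must prefer the primary hydroxyl over the other benzylic hydroxyl and over the neighbouring arene, and must stop before the product ionises again.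

16 ⇒ 15 ⇒ 14. No skeletal bond is cut; C7 is taken back from carbinol to ketone to cyclic dithioacetal. This reveals C7 as a carbon that can be introduced as a nucleophile, and it removes one stereocentre. The forward steps must unmask the ketone without oxidising the electron-rich rings and without enolising the adjacent centre C8, and then reduce it.

14 ⇒ 13. The two hydroxymethyl carbons are traced back to a lactone carbonyl (C9') and an acetal carbon (C9) joined through one oxygen, C9 also carrying the auxiliary 6. The flexible chain of 14 becomes a five-membered ring with two distinguishable faces and one controlling stereocentre that vanishes again on reduction. The forward step needs a hydride strong enough to take both carbons to the alcohol level and expel 6.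

13 ⇒ 2 + 8 + 10 (key disconnection). C7–C8 and C8'–C7' are cut. C8 is the β-carbon and C8' the α-carbon of 8, so C7 must arrive as a nucleophile (the anion 11 of 2) and C7' as an electrophile (10), by way of enolate 12. Three fragments of similar size result, the two aryl groups are told apart by polarity, and C8 and C8' are set relative to C9. In the bookkeeping of configuration, the (5R) acetal of 8 translates into (8R,8'R) of 19. The forward step must add 1,4 and not 1,2, must add anti to the auxiliary, must trap the enolate anti to the new C8 substituent, and must be quenched before the adduct reverts.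

2 ⇒ 1. The two C–S bonds at C7 are cut; a single thioacetalisation of a commercial aldehyde is required.

8 ⇒ 5 + 6, and 5 ⇒ 3 (through 4). The C9–O bond to the auxiliary is cut, leaving a racemic lactol and a cheap chiral alcohol. The forward step gives both acetal epimers, so it depends on crystallisation of 8 and acid recycling of 7. Compound 5 is traced to 3 by oxidative loss of the formyl carbon.

10 ⇒ 9. The O–benzyl bond of ring B is cut; a simple etherification of a commercial phenol.

## Other disconnections considered

Alternative 1: The cut runs through O–C7 and C7–C8, dismantling the ring A tetrahydrofuran. The fragments are a ring B dihydrofuran bearing the C9' hydroxymethyl group, [(2S,3R)-2-(3-benzyloxy-4,5-dimethoxyphenyl)-2,3-dihydrofuran-3-yl]methanol A2, and the dimethyl acetal of the ring A aldehyde A3.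
- Forward step: Me3SiOTf would exchange the C9' hydroxyl into A3. The C7 oxocarbenium ion would be attacked by the enol ether carbon C8 in a Prins-type closure, and methanol would cap the resulting C9 oxocarbenium ion to give the C9 methoxy acetal A1. Ionic reduction at C9 (Et3SiH, BF3·OEt2) would then lead to 18.
- In favour: one operation would form a C–C bond, a C–O bond, a ring and two stereocentres, with the cis fusion enforced. Only two operations would follow the key step, against five after step 5, and no sulfur and no auxiliary removal are involved. On these counts it is the better plan.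
- Against: A2 already contains C7' and C8' in the trans relation and in one absolute sense. The stereochemical problem is therefore moved into the precursor, whose enantioselective preparation should cost at least as many steps as steps 1–5. The orientation of ring A at C7 would be fixed in a compact bicyclic transition state in which the aryl group of the oxocarbenium ion may well prefer the concave face. A later acid equilibration has no clear bias towards the exo isomer, since exo,exo and exo,endo furofurans are close in energy. The enol ether and the benzylic C7'–O bond of A2 would both be exposed to the Lewis acid.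
- Comparison: the two plans are equal in telling ring A and ring B apart by polarity. The alternative sets C7 during C–C bond formation, whereas the chosen plan leaves C7 to a late C–O closure that is free to take the exo face. The alternative wins on steps after the key step and loses on steps before it.

Alternative 2: The cut runs through C7–O and C7'–O with both benzylic carbons at the CH2 level, giving (2R,3R)-2-(4-benzyloxy-3-methoxybenzyl)-3-(3-benzyloxy-4,5-dimethoxybenzyl)butane-1,4-diol A5.
- Forward step: DDQ would abstract hydride at C7, the cation would be taken up by the C9' hydroxyl, and a second abstraction at C7' with capture by the C9 hydroxyl would give the dibenzyl ether A4, which is the same compound as 18.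
- In favour: this is the shortest endgame, one step from A4 to the target, with no change of oxidation level at C7 or C7' by separate operations. A5 has only the stereocentres C8 and C8', which could come from the same butenolide conjugate addition with a benzylic halide as the enolate trap. It is therefore equal in the origin of absolute configuration and better in step economy. The exo closure would rest on the same kinetic preference as step 9, so the two plans are equal on that point.
- Against: hydride must be removed twice from unfunctionalised CH2 groups while the product carries two benzylic ether C–H bonds that are better hydride donors than those of A5, so over-oxidation would compete with the second closure. The para-methoxy group of ring B is flanked on both sides and twisted out of conjugation, which should make C7' the reluctant site. A cation at C7 lies in the ideal 1,4-relation to the electron-rich ring B for Friedel–Crafts closure to an aryltetralin.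
- Comparison: in the chosen plan both benzylic carbons arrive already oxygenated, so ionisation needs only catalytic acid and no oxidant is present when the sensitive product forms. The alternative is shorter but leans on a chemoselectivity that the substitution pattern of ring B does not favour.

Alternative 3: The cut runs through C8'–C7' and O–C9 with C9 as a carbonyl, leading back to the dihydrofuran enal (R)-2-(4-benzyloxy-3-methoxyphenyl)-2,5-dihydrofuran-3-carbaldehyde A7 and aldehyde 10.
- Forward step: the carbene from 1,3-dimesitylimidazolium chloride and DBU would add to the formyl group of A7. The resulting homoenolate would attack 10 through C8', C8 would be protonated, and the new alkoxide would be acylated by the acyl azolium to close the lactone A6. Reduction of the C9 lactone to the ether (i-Bu2AlH, then Et3SiH, BF3·OEt2) would lead to 18.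
- In favour: the step is catalytic and metal-free, needs no auxiliary, and makes a C–C bond, a ring and up to three stereocentres with enforced cis fusion. Ring B enters as the same aldehyde 10, so the plans are equal there; the alternative is better in atom economy.
- Against: A7 is an α-branched, β-substituted cyclic enal, the class least inclined to form a homoenolate. Its only stereocentre, C7, is benzylic, allylic, α to oxygen and vinylogously acidic, so DBU could erase it or lead on to the furan. Facial selectivity at C8' would depend on that remote centre. In homoenolate annulations the aryl group of the aldehyde tends to end up cis to the ring substituent, which here would place ring B on the concave face, and a lactone C–O bond at C7' is harder to re-ionise for correction than an ether. A7 would itself need an enantioselective synthesis.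
- Comparison: the chosen plan spends more steps and a stoichiometric auxiliary, but its three stereochemical decisions each rest on a dependable element (acetal face, anti trapping, exo cation closure), whereas the alternative concentrates them in one step controlled by a labile centre.

Key step: step 5

Assumption: the carbinol centre C7' is written (S) in 13–17 and C7 is left undefined in 16, because steps 5 and 8 cannot be relied on to control them and step 9 ionises and resets both; lignan locants are used for the skeleton throughout.

## Route

Step 1
Reactants: 1 4-benzyloxy-3-methoxybenzaldehyde (O-benzylvanillin)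
Product: 2 2-(4-benzyloxy-3-methoxyphenyl)-1,3-dithiane
Conditions: propane-1,3-dithiol (1.1 equiv), BF3·OEt2 (cat.), CH2Cl2, 0 °C → rt
Reagents that add atoms: propane-1,3-dithiol, SCCCS
Why: Acid-catalysed thioacetalisation of an aromatic aldehyde; the aryl benzyl and methyl ethers tolerate catalytic BF3·OEt2 at this temperature. The dithiane turns the formyl carbon (C7) into a masked acyl anion.

Step 2
Reactants: 3 furfural
Product: 5 5-hydroxyfuran-2(5H)-one (racemic), via furfural endoperoxide 4 (not isolated)
Conditions: O2, hν (visible), methylene blue (cat.), MeOH, rt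
Reagents that add atoms: dioxygen, O=O
Why: Dye-sensitised singlet-oxygen [4+2] cycloaddition to the furan gives endoperoxide 4, which methanol fragments with loss of the formyl carbon as methyl formate; a long-established oxidative degradation of furfural to the hydroxybutenolide.

Step 3
Reactants: 5 5-hydroxyfuran-2(5H)-one; 6 (1R,2S,5R)-menthol
Product: 8 (5R)-5-[(1R,2S,5R)-menthyloxy]furan-2(5H)-one, via (5S)-acetal epimer 7 (not isolated)
Conditions: CSA (cat.), toluene, reflux, azeotropic removal of water; crystallisation from hexane, −20 °C; mother liquor re-equilibrated with CSA (cat.) and recrystallised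
Reagents that add atoms: none
Why: Acid-catalysed acetalisation of the lactol carbon (C9) gives both acetal epimers, of which 8 is the crystalline one. Acid re-equilibration of the mother liquor through the ring oxocarbenium ion should convert 7 into further 8, so the C9 configuration is fixed by the auxiliary and by crystallisation.

Step 4
Reactants: 9 3-hydroxy-4,5-dimethoxybenzaldehyde
Product: 10 3-benzyloxy-4,5-dimethoxybenzaldehyde
Conditions: BnBr, K2CO3, DMF, rt
Reagents that add atoms: benzyl bromide, BrCc1ccccc1
Why: Williamson etherification of the phenoxide; the benzyl ether withstands the organolithium, hydride, oxidant and acid of the later steps.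

Step 5
Reactants: 2 2-(4-benzyloxy-3-methoxyphenyl)-1,3-dithiane; 8 (5R)-5-[(1R,2S,5R)-menthyloxy]furan-2(5H)-one; 10 3-benzyloxy-4,5-dimethoxybenzaldehyde
Product: 13 (3S,4R,5R)-4-[2-(4-benzyloxy-3-methoxyphenyl)-1,3-dithian-2-yl]-3-[(S)-(3-benzyloxy-4,5-dimethoxyphenyl)(hydroxy)methyl]-5-[(1R,2S,5R)-menthyloxy]dihydrofuran-2(3H)-one, via lithiated dithiane 11 (not isolated), via lithium enolate 12 (not isolated)
Conditions: 2 (1.05 equiv), n-BuLi (1.05 equiv), THF, −78 → −30 °C; then 8, −78 °C; then 10 (1.1 equiv), −78 °C; NH4Cl (aq) at −78 °C
Reagents that add atoms: none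
Why: n-BuLi removes the C2 proton of 2 to give the sulfur- and aryl-stabilised carbanion 11, which adds in Michael fashion to C8, the β-carbon of 8, and the lithium enolate 12 is intercepted at C8' by aldehyde 10 in an aldol addition; C7–C8 and C8'–C7' are formed and no ring is closed. The closest known reaction type is the tandem conjugate addition and enolate trapping of 2-aryl-1,3-dithiane anions with 5-alkoxyfuran-2(5H)-ones. C8 is controlled by the acetal centre C9: the menthyloxy group covers one face of the flat butenolide, so 11 enters anti to it, which corresponds to (8R) of the target. C8' is controlled by the new C8 substituent: the bulky dithianyl group sends 10 to the opposite face of 12, giving the 3,4-trans lactone, (8'R) of the target. C7' is set in the aldol transition state without dependable control and is drawn (S), which is tolerable because that centre is ionised in step 9. The step needs 1,4- rather than 1,2-addition, which the soft, charge-delocalised anion and the low temperature secure, and it needs the trans,trans lactone, which the two anti approaches secure. It also needs the adduct to persist, so the mixture is kept at −78 °C and quenched cold to prevent retro-aldol and retro-Michael reversal.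

Step 6
Reactants: 13 (3S,4R,5R)-4-[2-(4-benzyloxy-3-methoxyphenyl)-1,3-dithian-2-yl]-3-[(S)-(3-benzyloxy-4,5-dimethoxyphenyl)(hydroxy)methyl]-5-[(1R,2S,5R)-menthyloxy]dihydrofuran-2(3H)-one
Product: 14 (2R,3R)-2-[2-(4-benzyloxy-3-methoxyphenyl)-1,3-dithian-2-yl]-3-[(S)-(3-benzyloxy-4,5-dimethoxyphenyl)(hydroxy)methyl]butane-1,4-diol
Conditions: LiAlH4 (excess), THF, 0 °C → rt; H2O, then 15% NaOH (aq) work-up
Reagents that add atoms: none
Why: LiAlH4 reduces the lactone carbonyl (C9') to CH2OH and, after collapse of the acyloxy acetal, the liberated C9 aldehyde to CH2OH with expulsion of menthol, which is recovered. Dithiane, benzyl ethers and the C8 and C8' centres are not affected.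

Step 7
Reactants: 14 (2R,3R)-2-[2-(4-benzyloxy-3-methoxyphenyl)-1,3-dithian-2-yl]-3-[(S)-(3-benzyloxy-4,5-dimethoxyphenyl)(hydroxy)methyl]butane-1,4-diol
Product: 15 (2R,3R)-3-[(S)-(3-benzyloxy-4,5-dimethoxyphenyl)(hydroxy)methyl]-1-(4-benzyloxy-3-methoxyphenyl)-4-hydroxy-2-(hydroxymethyl)butan-1-one
Conditions: PhI(OCOCF3)2 (1.5 equiv), NaHCO3, MeCN–H2O (9:1), 0 °C
Reagents that add atoms: water, O
Why: Oxidative dethioacetalisation: the hypervalent iodine reagent activates sulfur, the aryl-stabilised thionium ion is captured by water and the aryl ketone is released. The buffer and the low temperature protect the enolisable C8 centre and the benzylic carbinol, and the ketone may rest in part as its lactol with the C9' hydroxyl.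

Step 8
Reactants: 15 (2R,3R)-3-[(S)-(3-benzyloxy-4,5-dimethoxyphenyl)(hydroxy)methyl]-1-(4-benzyloxy-3-methoxyphenyl)-4-hydroxy-2-(hydroxymethyl)butan-1-one
Product: 16 (2R,3R)-2-[(S)-(3-benzyloxy-4,5-dimethoxyphenyl)(hydroxy)methyl]-3-[(4-benzyloxy-3-methoxyphenyl)(hydroxy)methyl]butane-1,4-diol (both C7 epimers)
Conditions: NaBH4, MeOH–THF, 0 °C
Reagents that add atoms: none
Why: Borohydride reduction of the aryl ketone through its open form; no control at C7 is sought because this centre is ionised in step 9.

Step 9
Reactants: 16 (2R,3R)-2-[(S)-(3-benzyloxy-4,5-dimethoxyphenyl)(hydroxy)methyl]-3-[(4-benzyloxy-3-methoxyphenyl)(hydroxy)methyl]butane-1,4-diol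
Product: 18 (1S,3aR,4S,6aR)-1-(4-benzyloxy-3-methoxyphenyl)-4-(3-benzyloxy-4,5-dimethoxyphenyl)tetrahydro-1H,3H-furo[3,4-c]furan, via monocyclic tetrahydrofuran 17 (not isolated)
Conditions: CSA (0.1 equiv), CH2Cl2 (0.01 M), 0 °C → rt; Et3N quench as soon as 16 and 17 are consumed
Reagents that add atoms: none
Why: Acid ionises each para-alkoxybenzylic alcohol to a quinoid-stabilised cation that the 1,4-related primary hydroxyl captures in a 5-exo closure (C7 by the C9' oxygen, then C7' by the C9 oxygen), the cis fusion being dictated by the fixed C8 and C8' centres. In the favoured transition state each aryl group takes the convex face, which sets C7 and C7' as (S),(S) from either carbinol epimer. Catalytic acid, dilution and an early quench limit re-ionisation of the product and Friedel–Crafts capture.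

Step 10
Reactants: 18 (1S,3aR,4S,6aR)-1-(4-benzyloxy-3-methoxyphenyl)-4-(3-benzyloxy-4,5-dimethoxyphenyl)tetrahydro-1H,3H-furo[3,4-c]furan
Product: 19 4-[(1S,3aR,4S,6aR)-4-(3-hydroxy-4,5-dimethoxyphenyl)tetrahydro-1H,3H-furo[3,4-c]furan-1-yl]-2-methoxyphenol
Conditions: H2 (1 atm), 10% Pd/C, EtOAc, rt; stopped after uptake of 2 equiv of H2
Reagents that add atoms: none
Why: Hydrogenolysis of aryl benzyl ethers on palladium should be much faster than cleavage of the hindered ring benzylic C–O bonds in a neutral, aprotic solvent, so both phenols are released with the furofuran intact.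

## Compound list

1 | 4-benzyloxy-3-methoxybenzaldehyde (O-benzylvanillin) | COc1cc(C=O)ccc1OCc1ccccc1 | starting material
2 | 2-(4-benzyloxy-3-methoxyphenyl)-1,3-dithiane | COc1cc(C2SCCCS2)ccc1OCc1ccccc1 | intermediate
3 | furfural (furan-2-carbaldehyde) | O=Cc1ccco1 | starting material
4 | 2,3,7-trioxabicyclo[2.2.1]hept-5-ene-1-carbaldehyde (endoperoxide of furfural, racemic) | O=CC12C=CC(OO1)O2 | intermediate
5 | 5-hydroxyfuran-2(5H)-one (racemic) | O=C1C=CC(O)O1 | intermediate
6 | (1R,2S,5R)-menthol | C[C@@H]1CC[C@H]([C@@H](C1)O)C(C)C | starting material
7 | (5S)-5-[(1R,2S,5R)-menthyloxy]furan-2(5H)-one | O=C1C=C[C@@H](O[C@@H]2C[C@H](C)CC[C@H]2C(C)C)O1 | intermediate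
8 | (5R)-5-[(1R,2S,5R)-menthyloxy]furan-2(5H)-one | O=C1C=C[C@H](O[C@@H]2C[C@H](C)CC[C@H]2C(C)C)O1 | intermediate
9 | 3-hydroxy-4,5-dimethoxybenzaldehyde | COc1cc(C=O)cc(O)c1OC | starting material
10 | 3-benzyloxy-4,5-dimethoxybenzaldehyde | COc1cc(C=O)cc(OCc2ccccc2)c1OC | intermediate
11 | 2-(4-benzyloxy-3-methoxyphenyl)-2-lithio-1,3-dithiane | [Li]C1(SCCCS1)c1ccc(OCc2ccccc2)c(OC)c1 | intermediate
12 | lithium (4R,5R)-4-[2-(4-benzyloxy-3-methoxyphenyl)-1,3-dithian-2-yl]-5-[(1R,2S,5R)-menthyloxy]-4,5-dihydrofuran-2-olate | [Li]OC1=C[C@@H](C2(SCCCS2)c2ccc(OCc3ccccc3)c(OC)c2)[C@H](O[C@@H]2C[C@H](C)CC[C@H]2C(C)C)O1 | intermediate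
13 | (3S,4R,5R)-4-[2-(4-benzyloxy-3-methoxyphenyl)-1,3-dithian-2-yl]-3-[(S)-(3-benzyloxy-4,5-dimethoxyphenyl)(hydroxy)methyl]-5-[(1R,2S,5R)-menthyloxy]dihydrofuran-2(3H)-one | O=C1O[C@@H](O[C@@H]3C[C@H](C)CC[C@H]3C(C)C)[C@H](C3(SCCCS3)c3ccc(OCc4ccccc4)c(OC)c3)[C@H]1[C@H](O)c1cc(OCc2ccccc2)c(OC)c(OC)c1 | intermediate
14 | (2R,3R)-2-[2-(4-benzyloxy-3-methoxyphenyl)-1,3-dithian-2-yl]-3-[(S)-(3-benzyloxy-4,5-dimethoxyphenyl)(hydroxy)methyl]butane-1,4-diol | OC[C@H]([C@H](O)c1cc(OCc2ccccc2)c(OC)c(OC)c1)[C@H](CO)C1(SCCCS1)c1ccc(OCc2ccccc2)c(OC)c1 | intermediate
15 | (2R,3R)-3-[(S)-(3-benzyloxy-4,5-dimethoxyphenyl)(hydroxy)methyl]-1-(4-benzyloxy-3-methoxyphenyl)-4-hydroxy-2-(hydroxymethyl)butan-1-one | OC[C@H]([C@H](O)c1cc(OCc2ccccc2)c(OC)c(OC)c1)[C@H](CO)C(=O)c1ccc(OCc2ccccc2)c(OC)c1 | intermediate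
16 | (2R,3R)-2-[(S)-(3-benzyloxy-4,5-dimethoxyphenyl)(hydroxy)methyl]-3-[(4-benzyloxy-3-methoxyphenyl)(hydroxy)methyl]butane-1,4-diol (both C7 epimers) | OC[C@H]([C@H](O)c1cc(OCc2ccccc2)c(OC)c(OC)c1)[C@H](CO)C(O)c1ccc(OCc2ccccc2)c(OC)c1 | intermediate
17 | (S)-(3-benzyloxy-4,5-dimethoxyphenyl)[(3R,4R,5S)-5-(4-benzyloxy-3-methoxyphenyl)-4-(hydroxymethyl)tetrahydrofuran-3-yl]methanol | COc1cc([C@H]2OC[C@H]([C@H](O)c3cc(OCc4ccccc4)c(OC)c(OC)c3)[C@@H]2CO)ccc1OCc1ccccc1 | intermediate
18 | (1S,3aR,4S,6aR)-1-(4-benzyloxy-3-methoxyphenyl)-4-(3-benzyloxy-4,5-dimethoxyphenyl)tetrahydro-1H,3H-furo[3,4-c]furan | COc1cc([C@H]2OC[C@H]3[C@@H]2CO[C@@H]3c2cc(OCc4ccccc4)c(OC)c(OC)c2)ccc1OCc1ccccc1 | intermediate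
19 | 4-[(1S,3aR,4S,6aR)-4-(3-hydroxy-4,5-dimethoxyphenyl)tetrahydro-1H,3H-furo[3,4-c]furan-1-yl]-2-methoxyphenol | COc1cc([C@H]2OC[C@H]3[C@@H]2CO[C@@H]3c2cc(O)c(OC)c(OC)c2)ccc1O | target

## Step count and least certain steps

Total step count: 10. Longest linear sequence: 8 steps (3 → 5 → 8 → 13 → 14 → 15 → 16 → 18 → 19; steps 2, 3, 5, 6, 7, 8, 9, 10).

Step 5 (key step). The likeliest failure is reversal or incomplete trapping: the hindered lithium aldolate can revert to 12 and 10, and 12 can expel the stabilised anion 11 again if the mixture warms. Some 1,2-addition of 11 to the lactone carbonyl is the second possibility. The fallback separates the two bond formations; it sets out from 2 and 8 and returns at 13. The conjugate addition is run alone and quenched with a proton source at −78 °C to give the mono-adduct (4R,5R)-4-[2-(4-benzyloxy-3-methoxyphenyl)-1,3-dithian-2-yl]-5-[(1R,2S,5R)-menthyloxy]dihydrofuran-2(3H)-one F1, which can be purified and checked. Its enolate is then regenerated with LiN(i-Pr)2 at −78 °C (exchanged for the zinc enolate with ZnCl2 if the lithium aldolate reverts) and condensed with 10 to give 13.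

Step 7. Enolisation of the new aryl ketone at C8, with epimerisation or loss of the β-hydroxyl at C9, would destroy the cis relation needed for the bicycle. Attack of the iodine reagent on the electron-rich rings or on the free hydroxyls is the other concern. The fallback changes the order of events; it sets out from 13 and returns at 16. The thioketal is opened at the lactone stage, where only one hydroxyl is present, to give the keto lactone (3S,4R,5R)-4-(4-benzyloxy-3-methoxybenzoyl)-3-[(S)-(3-benzyloxy-4,5-dimethoxyphenyl)(hydroxy)methyl]-5-[(1R,2S,5R)-menthyloxy]dihydrofuran-2(3H)-one F2. LiAlH4 at −78 → 0 °C then reduces ketone, lactone carbonyl and acetal in one operation to 16. This saves a step, but the ketone of F2 has an acyloxy acetal in the β-position, so the reduction must be run cold and the compound is not stored.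

Step 9. Three processes threaten the closure: capture of a benzylic cation by the other benzylic hydroxyl (a 2,5-diaryltetrahydrofuran), Friedel–Crafts capture by the facing arene (an aryltetralin, irreversible), and re-ionisation of the product, which would level the exo,exo isomer with its C7 or C7' epimer. The fallback closes the rings one at a time so that only one cation and one reachable hydroxyl exist in each operation; it sets out from 14 and returns at 18. Catalytic acid on 14, in which C7 is still a thioketal, closes the ring B tetrahydrofuran to give [(2S,3R,4R)-2-(3-benzyloxy-4,5-dimethoxyphenyl)-4-[2-(4-benzyloxy-3-methoxyphenyl)-1,3-dithian-2-yl]tetrahydrofuran-3-yl]methanol F3. Oxidative hydrolysis as in step 7 gives (4-benzyloxy-3-methoxyphenyl)[(3R,4R,5S)-5-(3-benzyloxy-4,5-dimethoxyphenyl)-4-(hydroxymethyl)tetrahydrofuran-3-yl]methanone F4. NaBH4 gives the corresponding carbinol (4-benzyloxy-3-methoxyphenyl)[(3R,4R,5S)-5-(3-benzyloxy-4,5-dimethoxyphenyl)-4-(hydroxymethyl)tetrahydrofuran-3-yl]methanol F5 as a C7 mixture. A second brief acid treatment, in which only the C9' hydroxyl can reach the C7 cation, gives 18.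

Step 10. Hydrogenolytic opening of the ring bonds C7–O or C7'–O may occur alongside or after debenzylation, since both are benzylic ethers activated by para-oxygenated rings, and it becomes more likely once the free phenols appear. The fallback moves debenzylation in front of ring formation; it sets out from 16 and returns at 19. Hydrogenolysis of 16 (H2, 10% Pd/C, EtOAc) gives the bis-phenol tetraol (2R,3R)-2-[(S)-hydroxy(3-hydroxy-4,5-dimethoxyphenyl)methyl]-3-[hydroxy(4-hydroxy-3-methoxyphenyl)methyl]butane-1,4-diol F6, in which the benzylic C–O bonds are hydroxyls and should be slow to cleave on palladium under neutral conditions. Catalytic acid at high dilution then closes both rings to 19, the ring A carbinol ionising through a para-quinone methide. No palladium is applied to the finished furofuran.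

## Further compounds

F1 | step 5 | (4R,5R)-4-[2-(4-benzyloxy-3-methoxyphenyl)-1,3-dithian-2-yl]-5-[(1R,2S,5R)-menthyloxy]dihydrofuran-2(3H)-one | O=C1O[C@@H](O[C@@H]3C[C@H](C)CC[C@H]3C(C)C)[C@H](C3(SCCCS3)c3ccc(OCc4ccccc4)c(OC)c3)C1
F2 | step 7 | (3S,4R,5R)-4-(4-benzyloxy-3-methoxybenzoyl)-3-[(S)-(3-benzyloxy-4,5-dimethoxyphenyl)(hydroxy)methyl]-5-[(1R,2S,5R)-menthyloxy]dihydrofuran-2(3H)-one | O=C1O[C@@H](O[C@@H]3C[C@H](C)CC[C@H]3C(C)C)[C@H](C(=O)c3ccc(OCc4ccccc4)c(OC)c3)[C@H]1[C@H](O)c1cc(OCc2ccccc2)c(OC)c(OC)c1
F3 | step 9 | [(2S,3R,4R)-2-(3-benzyloxy-4,5-dimethoxyphenyl)-4-[2-(4-benzyloxy-3-methoxyphenyl)-1,3-dithian-2-yl]tetrahydrofuran-3-yl]methanol | OC[C@H]1[C@@H](C2(SCCCS2)c2ccc(OCc3ccccc3)c(OC)c2)CO[C@@H]1c1cc(OCc2ccccc2)c(OC)c(OC)c1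
F4 | step 9 | (4-benzyloxy-3-methoxyphenyl)[(3R,4R,5S)-5-(3-benzyloxy-4,5-dimethoxyphenyl)-4-(hydroxymethyl)tetrahydrofuran-3-yl]methanone | OC[C@H]1[C@@H](C(=O)c2ccc(OCc3ccccc3)c(OC)c2)CO[C@@H]1c1cc(OCc2ccccc2)c(OC)c(OC)c1
F5 | step 9 | (4-benzyloxy-3-methoxyphenyl)[(3R,4R,5S)-5-(3-benzyloxy-4,5-dimethoxyphenyl)-4-(hydroxymethyl)tetrahydrofuran-3-yl]methanol (both carbinol epimers) | OC[C@H]1[C@@H](C(O)c2ccc(OCc3ccccc3)c(OC)c2)CO[C@@H]1c1cc(OCc2ccccc2)c(OC)c(OC)c1
F6 | step 10 | (2R,3R)-2-[(S)-hydroxy(3-hydroxy-4,5-dimethoxyphenyl)methyl]-3-[hydroxy(4-hydroxy-3-methoxyphenyl)methyl]butane-1,4-diol (both C7 epimers) | OC[C@H]([C@H](O)c1cc(O)c(OC)c(OC)c1)[C@H](CO)C(O)c1ccc(O)c(OC)c1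
A1 | alternative 1 | compound 18 carrying a methoxy group on C9 (cyclic methyl acetal, both C9 epimers) | COc1cc([C@H]2OC[C@H]3[C@@H]2C(OC)O[C@@H]3c2cc(OCc4ccccc4)c(OC)c(OC)c2)ccc1OCc1ccccc1
A2 | alternative 1 | [(2S,3R)-2-(3-benzyloxy-4,5-dimethoxyphenyl)-2,3-dihydrofuran-3-yl]methanol | OC[C@H]1C=CO[C@@H]1c1cc(OCc2ccccc2)c(OC)c(OC)c1
A3 | alternative 1 | 4-benzyloxy-3-methoxybenzaldehyde dimethyl acetal | COc1cc(C(OC)OC)ccc1OCc1ccccc1
A4 | alternative 2 | O,O'-dibenzyl ether of the target (identical with 18) | COc1cc([C@H]2OC[C@H]3[C@@H]2CO[C@@H]3c2cc(OCc4ccccc4)c(OC)c(OC)c2)ccc1OCc1ccccc1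
A5 | alternative 2 | (2R,3R)-2-(4-benzyloxy-3-methoxybenzyl)-3-(3-benzyloxy-4,5-dimethoxybenzyl)butane-1,4-diol | OC[C@H](Cc1cc(OCc2ccccc2)c(OC)c(OC)c1)[C@H](CO)Cc1ccc(OCc2ccccc2)c(OC)c1
A6 | alternative 3 | (3S,3aR,6S,6aS)-6-(4-benzyloxy-3-methoxyphenyl)-3-(3-benzyloxy-4,5-dimethoxyphenyl)tetrahydro-1H,3H-furo[3,4-c]furan-1-one (compound 18 with C9 as a lactone carbonyl) | COc1cc([C@H]2OC[C@H]3[C@@H]2C(=O)O[C@@H]3c2cc(OCc4ccccc4)c(OC)c(OC)c2)ccc1OCc1ccccc1
A7 | alternative 3 | (R)-2-(4-benzyloxy-3-methoxyphenyl)-2,5-dihydrofuran-3-carbaldehyde | COc1cc([C@H]2OCC=C2C=O)ccc1OCc1ccccc1
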